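(The numbers in the tables were generated by integration from invented constants; scatter was added.)

**Your question.** Work with the fraction of target left and not with the fraction made, since that is what the share you want measures, and your hunch that the warm flask comes out dirtiest is a fair place to start.

common to all: substrate 20 mM
- Sunday's: fresh partner 1.5 equiv; coupling partner 1 equiv; temperature −5 °C; run made earlier
- Wednesday's: fresh partner 1.5 equiv; coupling partner 1.5 equiv; temperature 17 °C; run made earlier
- Monday's: fresh partner 2.2 equiv; coupling partner 2 equiv; temperature −5 °C; run made earlier
- dawn: fresh partner 1.50 equiv; coupling partner 2.00 equiv; at 25 °C until 4.0 h, from then on at −15 °C; time 20 h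
- summer: fresh partner 1.50 equiv; coupling partner 2.00 equiv; temperature 5 °C; time 20 h
- autumn: fresh partner 1.50 equiv; coupling partner 2.00 equiv; temperature −15 °C; time 20 h
- midnight: fresh partner 1.50 equiv; coupling partner 2.00 equiv; temperature 25 °C; time 20 h

- Sunday's (time / h: target / %, over-reaction product / %): 2.50: 0, 0.4; 6.00: 0, 0.6; 12.0: 0, 0; 20.0: 0.2, 0.1
- Wednesday's (time / h: target / %, over-reaction product / %): 0.500: 0.1, 0.5; 1.00: 0.1, 0.3; 3.00: 2.7, 0.4; 6.00: 9.1, 0
- Monday's (time / h: target / %, over-reaction product / %): 2.50: 1.1, 0; 6.00: 0.6, 0.3; 12.0: 1.2, 0.7; 20.0: 2.1, 0.3

(readings scatter by 0.5 percentage points)

- percent here means substrate units held: one side product counts as two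
- the numbers in the tables scatter with a standard deviation of 0.5 percentage points
- candidate steps: substrate + coupling partner -> open intermediate; coupling partner + fresh partner -> second intermediate; open intermediate + second intermediate -> target; coupling partner + target -> over-reaction product; substrate + target -> side product

1. the flask with the highest share of target in all that became target or over-reaction product or side product ("all alike" if they lie within 1.5 percentage points) (dawn / summer / autumn / midnight / all alike)
2. share of target in all that became target or over-reaction product or side product, dawn
3. share of target in all that became target or over-reaction product or side product, summer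
4. share of target in all that became target or over-reaction product or side product, autumn
5. share of target in all that became target or over-reaction product or side product, midnight

**Loss rate.** The number to carry is the loss rate, the fraction of the target present that is lost per hour, a pseudo-first-order constant for as long as [coupling partner] and [substrate] hold steady. Target made steadily over a time has a mean age of half that time, so the fraction left is close to the exponential of minus the loss rate times that age. Wednesday's last reading shows 9.1% of target and 0% of over-reaction product, and allowing 2 standard deviations of 0.5 percentage points for that zero gives a ceiling on Wednesday's loss to over-reaction product of 0.0366 h⁻¹. The side product was never read, so I let this ceiling stand for the whole loss.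

**My number.** Carrying Wednesday's ceiling, read at 17 °C, unchanged to midnight at 25 °C over 20 h gives a fraction left of 69.3%, which is my own rough estimate for midnight and lies below the forecast's.

**The forecast.** It names autumn as the cleanest, with dawn 91%, summer 93%, autumn 96% and midnight 76%, on the ground that “Flasks that make little target therefore stay clean”.

**The result.** Autumn does come highest at 99.6%, with dawn 95.2% and summer 96.5%, but midnight gives 83.6%, which is 7.6 points above the forecast.

    substrate + coupling partner → open intermediate (k = 8.20 M⁻¹ h⁻¹, Ea = 66.0 kJ mol⁻¹)
    coupling partner + fresh partner → second intermediate (k = 2.00 M⁻¹ h⁻¹, Ea = 78.0 kJ mol⁻¹)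
    open intermediate + second intermediate → target (k = 78.0 M⁻¹ h⁻¹, Ea = 47.0 kJ mol⁻¹)
    coupling partner + target → over-reaction product (k = 0.930 M⁻¹ h⁻¹, Ea = 83.0 kJ mol⁻¹)
    substrate + target → side product (k = 0.670 M⁻¹ h⁻¹, Ea = 62.0 kJ mol⁻¹)
    (constants at 25 °C)

**Midnight's supply.** Read back from its share with the same mean age, midnight's loss rate, averaged over the run, is 0.0179 h⁻¹, below Wednesday's ceiling. The shrinking supply of coupling partner, down to 17% of its charge at the end, is part of what keeps midnight's share up: with that supply held, the same flask gives 62.8% against 83.6%. Summer, at 5 °C and with 64% of its coupling partner still there at the end, reads back from its share at 0.00352 h⁻¹.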